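Early on, in maple, the flask asked about, D is still going in: 3 portions, the last at 5.00 min, well before the first reading at 0.333 h, so I treat the addition as a single charge.

| setting | maple | ash | flask |
|---|---|---|---|
| D | 0.20 M (in portions, 3) | 0.13 M (in portions, 3) | 0.20 M (in portions, 3) |
| E | 0.95 equiv | 0.95 equiv | 0.950 equiv |
| J | 0.010 M | 0.010 M | 0.0100 M |
| remark | the very flask that is asked about, followed so far; portions every 2.5 min | run made earlier; portions every 2.5 min | the portions of D follow each other after 2.5 min, the first at the start |
| time |  |  | 15 h |

| run | time / h | D / % | Z / % |
|---|---|---|---|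
| maple | 0.333 | 60 | 6 |
| maple | 0.833 | 53 | 18 |
| maple | 1.50 | 51 | 24 |
| maple | 2.50 | 50 | 27 |
| maple | 3.00 | 47 | 25 |
| maple | 5.00 | 47 | 24 |
| ash | 0.833 | 53 | 14 |
| ash | 1.33 | 50 | 19 |
| ash | 2.50 | 50 | 22 |
| ash | 4.00 | 47 | 25 |
| ash | 6.00 | 46 | 23 |
| ash | 10.0 | 51 | 27 |

(standard deviation of a reading: 2 percentage points)

- what may be going on: G + J -> L; E -> Q; 2 Q -> X; G + Q -> Z; D <-> G
- the reaction counts as stopped when no species that holds the D changes by six tenths of a point or more over the second half of the time

1. why nothing more happens at 15 h, or that something still does (E has run out first / all of D has reacted / forward and back rates have come level / it is still moving)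
2. conversion of D at 15 h
3. amount of Z at 15 h, in percent of the D charged

The first rung of my ladder is the exchange D ⇌ G. At 0.333 h maple holds 60% D and 6% Z, and I book J, one for one, as L, which is at most 5.00% of the D charged. The balance then gives a ratio G/D of 0.483, so I take the exchange as level within that first reading.

The next rung is the rise of Z: by 1.50 h maple reads Z at 24% and D at 51%, G feeding Z and D refilling G.

On the last rung, the readings from 2.50 h on, D averages 48.0% and Z 25.3%, which leaves G at 21.7%. I carry K, the G/D ratio at rest, an equilibrium constant read from a balance: 0.451. The ash run, booked likewise over its last three readings, reads 0.402, and with a scatter of 2 percentage points per reading I keep maple's value.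

The rule follows: D at rest is the charge less Z and L, divided by one plus K. In maple Z stays flat with G standing, so I infer that the feed of Q from E has stopped, and at 15 h I commit to Z 25.3% and conversion 52.0%.

The forecast says E has run out first, 52% and 25%, on the ground “With E gone, nothing drains G, and D/G just sit at equilibrium”.

The flask gives E has run out first, conversion 52.7% and Z 26.4%.

    G + J → L (k = 6.00 /M/min)
    E → Q (k = 0.0620 /min)
    2 Q → X (k = 0.630 /M/min)
    G + Q → Z (k = 0.350 /M/min)
    D ⇌ G (K = 0.450, k = 0.140 /min)

On this flask the rule turns Z and 5.00% of L into D 47.3%, and the flask holds 47.3%. With E at 0%, part of the reason that conversion stays near 52.7% is a pair acting together, the way back from G to D and the path from 2 Q to X: the run without the way back reaches 100%, the run without the path to X 96.5%. In the neighbour flask with 3.80 equiv of E, Z reaches 45.8% with 5.00% of L, so the same K gives D 33.9%, and that flask holds 34%.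

(The earlier runs and the new flask are simulated with constants of no real substance; scatter was added.)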